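**Retrosynthetic overview**
- The last bond made is the (Z)-ylidene C=C of the butenolide (ring B), by vinylogous aldol condensation of a ring C–ring B butenolide with a ring A polyenynal.
- The trans-5,6-diol of ring C comes from acid hydrolysis (inversion at C5) of an oxirane cis to the 3-OH. That oxirane and ring B are closed in one flask from an acyclic (Z)-iodo-dienol: CO supplies the lactone carbonyl and the ring hydroxyl steers the epoxidation.
- The iodo-dienol comes from a dienynol (hydroalumination/iodination), made by two Stille couplings on a hydroxy enol triflate. The same triflate gives the ring A half by Sonogashira coupling and two Wittig extensions.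
- The carbocycles of rings A and C are not built; both come from (4R,6R)-actinol, the only source of chirality. Ring order: oxirane and ring B together (step 6), oxirane opened (step 7).

Assumption: (4R,6R)-actinol is bought as the bulk zeaxanthin intermediate.

**Step 1**
Reactants: 1 (4R,6R)-4-hydroxy-2,2,6-trimethylcyclohexan-1-one (actinol)
Product: 2 (4R,6R)-2,2,6-trimethyl-4-(triethylsilyloxy)cyclohexan-1-one
Conditions: Et3SiCl, imidazole, DMF, 0 °C to rt
Reagents that add atoms: triethylsilyl chloride CC[Si](Cl)(CC)CC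
Why: Imidazole-mediated silylation masks the hydroxyl so that only the ketone is deprotonated in the next step, and no stereocentre is touched.

**Step 2**
Reactants: 2 (4R,6R)-2,2,6-trimethyl-4-(triethylsilyloxy)cyclohexan-1-one
Product: 4 (R)-4-hydroxy-2,6,6-trimethylcyclohex-1-en-1-yl trifluoromethanesulfonate, via triethylsilyl-protected enol triflate 3 (not isolated)
Conditions: LiN(i-Pr)2, THF, −78 °C; PhNTf2, −78 °C to rt; then PPTS (cat.), MeOH, rt
Reagents that add atoms: N-phenylbis(trifluoromethanesulfonimide) O=S(=O)(N(c1ccccc1)S(=O)(=O)C(F)(F)F)C(F)(F)F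
Why: Enolisation is possible only toward the methine carbon because the other α-carbon is quaternary, so enolate O-triflation (McMurry–Scott enol triflate synthesis) gives the tetrasubstituted enol triflate regiospecifically, and PPTS methanolysis then removes the labile silyl ether without touching the vinyl triflate or the carbinol centre.

**Step 3**
Reactants: 4 (R)-4-hydroxy-2,6,6-trimethylcyclohex-1-en-1-yl trifluoromethanesulfonate; 5 (E)-1,2-bis(tributylstannyl)ethene (3 equiv)
Product: 6 (R)-3,5,5-trimethyl-4-[(E)-2-(tributylstannyl)ethenyl]cyclohex-3-en-1-ol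
Conditions: Pd2(dba)3 (2.5 mol%), AsPh3 (20 mol%), LiCl, NMP, 60 °C
Reagents that add atoms: none
Why: Stille coupling of the hindered alkenyl triflate under Farina conditions with excess bis-stannane stops at mono-coupling and transfers the (E)-ethene unit with retention of geometry.

**Step 4**
Reactants: 6 (R)-3,5,5-trimethyl-4-[(E)-2-(tributylstannyl)ethenyl]cyclohex-3-en-1-ol; 7 3-bromoprop-2-yn-1-ol
Product: 8 (R)-4-[(E)-5-hydroxypent-1-en-3-yn-1-yl]-3,5,5-trimethylcyclohex-3-en-1-ol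
Conditions: Pd2(dba)3 (2.5 mol%), P(2-furyl)3 (10 mol%), DMF, rt
Reagents that add atoms: none
Why: Stille coupling of an alkenylstannane with a 1-bromoalkyne keeps the (E)-alkene geometry and tolerates both free hydroxyls.

**Step 5**
Reactants: 8 (R)-4-[(E)-5-hydroxypent-1-en-3-yn-1-yl]-3,5,5-trimethylcyclohex-3-en-1-ol
Product: 10 (R)-4-[(1E,3Z)-5-hydroxy-3-iodopenta-1,3-dien-1-yl]-3,5,5-trimethylcyclohex-3-en-1-ol, via cyclic sodium alkenylalanate 9 (not isolated)
Conditions: NaAlH2(OCH2CH2OCH3)2 (3.5 equiv), THF, 0 °C to rt; then I2, THF, −78 to 0 °C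
Reagents that add atoms: iodine II
Why: Alkoxide-directed trans-hydroalumination of the propargylic alcohol (Corey-type reduction) puts aluminium on the dienyl-bearing carbon inside a five-membered alanate, and iodinolysis with retention gives the (Z)-3-iodoallylic alcohol with iodine cis to CH2OH.

**Step 6 (key step: ring B and the oxirane are formed in one flask)**
Reactants: 10 (R)-4-[(1E,3Z)-5-hydroxy-3-iodopenta-1,3-dien-1-yl]-3,5,5-trimethylcyclohex-3-en-1-ol
Product: 12 3-[(E)-2-[(1R,4S,6S)-4-hydroxy-2,2,6-trimethyl-7-oxabicyclo[4.1.0]heptan-1-yl]ethenyl]furan-2(5H)-one, via dienyl butenolide 11 (not isolated)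
Conditions: PdCl2(PPh3)2 (5 mol%), K2CO3, CO (1 atm), THF, 40 °C; then filter, CH2Cl2, VO(acac)2 (5 mol%), t-BuOOH (decane), 0 °C to rt
Reagents that add atoms: carbon monoxide [C-]#[O+]; tert-butyl hydroperoxide CC(C)(C)OO
Why: Cowell–Stille carbonylative lactonisation (oxidative addition, CO insertion, capture of the acylpalladium by the cis CH2OH) closes the butenolide, and in the same flask Sharpless–Michaelson vanadium-catalysed epoxidation is delivered by the homoallylic ring hydroxyl to its own face of the only electron-rich (tetrasubstituted) alkene, setting C5 and C6 as the oxirane cis to the 3-OH.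

**Step 7**
Reactants: 12 3-[(E)-2-[(1R,4S,6S)-4-hydroxy-2,2,6-trimethyl-7-oxabicyclo[4.1.0]heptan-1-yl]ethenyl]furan-2(5H)-one
Product: 13 3-[(E)-2-[(1R,2R,4S)-1,2,4-trihydroxy-2,6,6-trimethylcyclohexyl]ethenyl]furan-2(5H)-one
Conditions: HClO4 (5 mol%), THF/H2O 3:1, 0 °C
Reagents that add atoms: water O
Why: Acid-catalysed epoxide hydrolysis goes by backside attack of water at C5, because C6 is neopentyl and its cation is destabilised by the vinylogous lactone, so C5 is inverted and the trans-diaxial 5,6-diol of the target results.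

**Step 8**
Reactants: 4 (R)-4-hydroxy-2,6,6-trimethylcyclohex-1-en-1-yl trifluoromethanesulfonate; 14 (E)-3-methylpent-2-en-4-yn-1-ol
Product: 15 (R)-4-[(E)-5-hydroxy-3-methylpent-3-en-1-yn-1-yl]-3,5,5-trimethylcyclohex-3-en-1-ol
Conditions: Pd(PPh3)4 (5 mol%), CuI (10 mol%), i-Pr2NH, DMF, 50 °C
Reagents that add atoms: none
Why: Sonogashira coupling of the enol triflate with the terminal alkyne installs the ring A enyne and leaves the preset (E)-trisubstituted alkene untouched.

**Step 9**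
Reactants: 15 (R)-4-[(E)-5-hydroxy-3-methylpent-3-en-1-yn-1-yl]-3,5,5-trimethylcyclohex-3-en-1-ol
Product: 16 [(E)-5-[(R)-4-hydroxy-2,6,6-trimethylcyclohex-1-en-1-yl]-3-methylpent-2-en-4-yn-1-yl]triphenylphosphonium bromide
Conditions: PPh3·HBr, MeOH, rt
Reagents that add atoms: triphenylphosphine hydrobromide [Br-].c1ccc(cc1)[PH+](c1ccccc1)c1ccccc1
Why: The primary allylic alcohol is converted directly into the allylic phosphonium salt (the standard preparation of carotenoid C15 Wittig salts), while the secondary ring hydroxyl is inert.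

**Step 10**
Reactants: 16 C15 phosphonium bromide; 17 (E)-4,4-dimethoxybut-2-enal
Product: 19 (2E,4E,6E)-9-[(R)-4-hydroxy-2,6,6-trimethylcyclohex-1-en-1-yl]-7-methylnona-2,4,6-trien-8-ynal, via dimethyl acetal 18 (not isolated)
Conditions: NaOMe, CH2Cl2/MeOH, 0 °C to rt; then p-TsOH (cat.), acetone/H2O, rt; I2 (cat.), CH2Cl2, rt
Reagents that add atoms: water O
Why: Wittig olefination builds the new disubstituted alkene, acetal hydrolysis frees the aldehyde, and iodine-catalysed equilibration converts any (Z)-isomer at the new bond into the all-(E) polyene.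

**Step 11**
Reactants: 19 (2E,4E,6E)-9-[(R)-4-hydroxy-2,6,6-trimethylcyclohex-1-en-1-yl]-7-methylnona-2,4,6-trien-8-ynal; 20 2-(triphenylphosphoranylidene)propanal
Product: 21 (2E,4E,6E,8E)-11-[(R)-4-hydroxy-2,6,6-trimethylcyclohex-1-en-1-yl]-2,9-dimethylundeca-2,4,6,8-tetraen-10-ynal
Conditions: toluene, 80 °C
Reagents that add atoms: none
Why: Wittig reaction with a stabilised formyl ylide gives the (E)-2-methyl enal selectively and reacts only once because the product enal is less electrophilic.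

**Step 12**
Reactants: 13 3-[(E)-2-[(1R,2R,4S)-1,2,4-trihydroxy-2,6,6-trimethylcyclohexyl]ethenyl]furan-2(5H)-one; 21 (2E,4E,6E,8E)-11-[(R)-4-hydroxy-2,6,6-trimethylcyclohex-1-en-1-yl]-2,9-dimethylundeca-2,4,6,8-tetraen-10-ynal
Product: 26 CNP0163979.1, via persilylated silyloxyfuran 22 (not isolated), via silylated aldehyde 23 (not isolated), via silylated aldol adduct 24 (not isolated), via silylated target 25 (not isolated)
Conditions: Me3SiOTf (6 equiv), i-Pr2NEt (8 equiv), CH2Cl2, −78 to −20 °C; DBU, −20 to 0 °C; then HF·pyridine, pyridine, THF, 0 °C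
Reagents that add atoms: none
Why: In a Boukouvalas-type one-pot vinylogous Mukaiyama aldol/β-elimination the transient 2-silyloxyfuran attacks the aldehyde through its γ-carbon, DBU expels the β-silyloxy group (E1cB) to give the thermodynamically preferred (Z)-ylidenebutenolide, and buffered fluoride removes the temporary silyl ethers without changing any stereocentre.

**Compound list**
1 | (4R,6R)-4-hydroxy-2,2,6-trimethylcyclohexan-1-one (actinol) | O=C1C(C)(C)C[C@H](O)C[C@H]1C | starting material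
2 | (4R,6R)-2,2,6-trimethyl-4-(triethylsilyloxy)cyclohexan-1-one | O=C1C(C)(C)C[C@H](O[Si](CC)(CC)CC)C[C@H]1C | intermediate
3 | (R)-2,6,6-trimethyl-4-(triethylsilyloxy)cyclohex-1-en-1-yl trifluoromethanesulfonate | CC1=C(OS(=O)(=O)C(F)(F)F)C(C)(C)C[C@H](O[Si](CC)(CC)CC)C1 | intermediate (not isolated)
4 | (R)-4-hydroxy-2,6,6-trimethylcyclohex-1-en-1-yl trifluoromethanesulfonate | CC1=C(OS(=O)(=O)C(F)(F)F)C(C)(C)C[C@H](O)C1 | intermediate
5 | (E)-1,2-bis(tributylstannyl)ethene | CCCC[Sn](CCCC)(CCCC)/C=C/[Sn](CCCC)(CCCC)CCCC | starting material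
6 | (R)-3,5,5-trimethyl-4-[(E)-2-(tributylstannyl)ethenyl]cyclohex-3-en-1-ol | CC1=C(/C=C/[Sn](CCCC)(CCCC)CCCC)C(C)(C)C[C@H](O)C1 | intermediate
7 | 3-bromoprop-2-yn-1-ol | OCC#CBr | starting material
8 | (R)-4-[(E)-5-hydroxypent-1-en-3-yn-1-yl]-3,5,5-trimethylcyclohex-3-en-1-ol | CC1=C(/C=C/C#CCO)C(C)(C)C[C@H](O)C1 | intermediate
9 | cyclic sodium alkenylalanate of 8 (five-membered C–Al–O ring; Al on the dienyl-bearing carbon; ring hydroxyl drawn free) | CC1=C(/C=C/C2=CCO[Al-]2(OCCOC)OCCOC)C(C)(C)C[C@H](O)C1.[Na+] | intermediate (not isolated)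
10 | (R)-4-[(1E,3Z)-5-hydroxy-3-iodopenta-1,3-dien-1-yl]-3,5,5-trimethylcyclohex-3-en-1-ol | CC1=C(/C=C/C(I)=C/CO)C(C)(C)C[C@H](O)C1 | intermediate
11 | 3-[(E)-2-[(R)-4-hydroxy-2,6,6-trimethylcyclohex-1-en-1-yl]ethenyl]furan-2(5H)-one | CC1=C(/C=C/C2=CCOC2=O)C(C)(C)C[C@H](O)C1 | intermediate (not isolated)
12 | 3-[(E)-2-[(1R,4S,6S)-4-hydroxy-2,2,6-trimethyl-7-oxabicyclo[4.1.0]heptan-1-yl]ethenyl]furan-2(5H)-one (oxirane cis to the hydroxyl) | O=C1OCC=C1/C=C/[C@@]2(O3)C(C)(C)C[C@H](O)C[C@@]23C | intermediate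
13 | 3-[(E)-2-[(1R,2R,4S)-1,2,4-trihydroxy-2,6,6-trimethylcyclohexyl]ethenyl]furan-2(5H)-one | O=C1OCC=C1/C=C/[C@@]2(O)C(C)(C)C[C@H](O)C[C@@]2(C)O | intermediate
14 | (E)-3-methylpent-2-en-4-yn-1-ol | C#C/C(C)=C/CO | starting material
15 | (R)-4-[(E)-5-hydroxy-3-methylpent-3-en-1-yn-1-yl]-3,5,5-trimethylcyclohex-3-en-1-ol | CC1=C(C#C/C(C)=C/CO)C(C)(C)C[C@H](O)C1 | intermediate
16 | [(E)-5-[(R)-4-hydroxy-2,6,6-trimethylcyclohex-1-en-1-yl]-3-methylpent-2-en-4-yn-1-yl]triphenylphosphonium bromide | CC1=C(C#C/C(C)=C/C[P+](c2ccccc2)(c2ccccc2)c2ccccc2)C(C)(C)C[C@H](O)C1.[Br-] | intermediate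
17 | (E)-4,4-dimethoxybut-2-enal | COC(OC)/C=C/C=O | starting material
18 | dimethyl acetal of 19 (E/Z mixture at the new bond, drawn all-E) | CC1=C(C#C/C(C)=C/C=C/C=C/C(OC)OC)C(C)(C)C[C@H](O)C1 | intermediate (not isolated)
19 | (2E,4E,6E)-9-[(R)-4-hydroxy-2,6,6-trimethylcyclohex-1-en-1-yl]-7-methylnona-2,4,6-trien-8-ynal | CC1=C(C#C/C(C)=C/C=C/C=C/C=O)C(C)(C)C[C@H](O)C1 | intermediate
20 | 2-(triphenylphosphoranylidene)propanal | CC(C=O)=P(c1ccccc1)(c1ccccc1)c1ccccc1 | starting material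
21 | (2E,4E,6E,8E)-11-[(R)-4-hydroxy-2,6,6-trimethylcyclohex-1-en-1-yl]-2,9-dimethylundeca-2,4,6,8-tetraen-10-ynal | CC1=C(C#C/C(C)=C/C=C/C=C/C=C(C)/C=O)C(C)(C)C[C@H](O)C1 | intermediate
22 | 2-(trimethylsilyloxy)furan of 13 with all three ring hydroxyls as trimethylsilyl ethers | C[Si](C)(C)Oc1occc1/C=C/[C@@]1(O[Si](C)(C)C)C(C)(C)C[C@H](O[Si](C)(C)C)C[C@@]1(C)O[Si](C)(C)C | intermediate (not isolated)
23 | trimethylsilyl ether of 21 | CC1=C(C#C/C(C)=C/C=C/C=C/C=C(C)/C=O)C(C)(C)C[C@H](O[Si](C)(C)C)C1 | intermediate (not isolated)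
24 | γ-(1-silyloxyalkyl)butenolide aldol adduct, penta(trimethylsilyl) ether, mixture at the two new carbinol/lactone centres | CC1=C(C#C/C(C)=C/C=C/C=C/C=C(C)/C(O[Si](C)(C)C)C2C=C(/C=C/[C@@]3(O[Si](C)(C)C)C(C)(C)C[C@H](O[Si](C)(C)C)C[C@@]3(C)O[Si](C)(C)C)C(=O)O2)C(C)(C)C[C@H](O[Si](C)(C)C)C1 | intermediate (not isolated)
25 | tetra(trimethylsilyl) ether of 26 | CC1=C(C#C/C(C)=C/C=C/C=C/C=C(C)/C=C2C=C(/C=C/[C@@]3(O[Si](C)(C)C)C(C)(C)C[C@H](O[Si](C)(C)C)C[C@@]3(C)O[Si](C)(C)C)C(=O)O/2)C(C)(C)C[C@H](O[Si](C)(C)C)C1 | intermediate (not isolated)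
26 | CNP0163979.1: (5Z)-3-[(E)-2-[(1R,2R,4S)-1,2,4-trihydroxy-2,6,6-trimethylcyclohexyl]ethenyl]-5-[(2E,4E,6E,8E)-11-[(R)-4-hydroxy-2,6,6-trimethylcyclohex-1-en-1-yl]-2,9-dimethylundeca-2,4,6,8-tetraen-10-yn-1-ylidene]furan-2(5H)-one | CC1=C(C#C/C(C)=C/C=C/C=C/C=C(C)/C=C2C=C(/C=C/[C@@]3(O)C(C)(C)C[C@H](O)C[C@@]3(C)O)C(=O)O/2)C(C)(C)C[C@H](O)C1 | target

**Totals**
Total step count: 12. Longest linear sequence: 8 (steps 1, 2, 3, 4, 5, 6, 7, 12).

**Three steps most likely to fail**

Step 12 (highest risk). The tertiary allylic C–OSiMe3 next to the electron-rich silyloxyfuran can ionise under the silyl triflate, and the ylidene may form as an E/Z mixture. The fallback sets out from 21 and 4 and comes back at 26 with a Stille endgame in which ring C is attached last. Compound 21 is homologated with the Ohira–Bestmann reagent (K2CO3, MeOH) to the terminal alkyne F2. Tandem Sonogashira coupling/5-exo-dig lactonisation of F2 with (E)-2,3-dibromoacrylic acid (Pd(PPh3)4, CuI, Et3N, MeCN) gives the bromo ylidenebutenolide F3. In parallel, 4 is coupled with tributyl(ethynyl)stannane (Pd(PPh3)4, LiCl) to the enyne F4. F4 is epoxidised with VO(acac)2/t-BuOOH to the epoxy alkyne F5 and hydrolysed with dilute HClO4 to the ethynyl triol F6. PdCl2(PPh3)2/Bu3SnH hydrostannation of F6 gives the vinylstannane F7. Stille coupling of F3 with F7 (Pd2(dba)3, AsPh3) gives 26 directly.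

Step 6. The iodo-triene may undergo side reactions before CO insertion, and the directed epoxidation may be slow or less face-selective on the conjugated ring alkene. The fallback sets out from 6 and comes back at 12. Compound 6 is coupled with purchased 3-bromofuran-2(5H)-one (Stille; Pd2(dba)3, AsPh3, CuI, NMP), so that the lactone ring is bought instead of being built with CO. This gives 11 as an isolated compound, which is epoxidised on its own with VO(acac)2/t-BuOOH to 12; steps 4 and 5 then fall away.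

Step 7. Ionisation at C6 would lead to allylic or furanoid by-products, and loss of inversion at C5 would give the cis-diol. The fallback sets out from 12 and comes back at 13. Buffered formolysis (HCO2H/HCO2Na, THF, 0 °C) opens the oxirane with a carboxylate nucleophile at C5 under much weaker acid to give the C5 formate F1. The formate is then cleaved with NaHCO3 in aqueous methanol to give 13.

Further compounds
F0 | step 6 | none | none
F1 | step 7 | C5 formate: 3-[(E)-2-[(1R,2R,4S)-2-(formyloxy)-1,4-dihydroxy-2,6,6-trimethylcyclohexyl]ethenyl]furan-2(5H)-one | O=C1OCC=C1/C=C/[C@@]2(O)C(C)(C)C[C@H](O)C[C@@]2(C)OC=O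
F2 | step 12 | terminal alkyne: (R)-3,5,5-trimethyl-4-[(3E,5E,7E,9E)-3,10-dimethyldodeca-3,5,7,9-tetraene-1,11-diyn-1-yl]cyclohex-3-en-1-ol | CC1=C(C#C/C(C)=C/C=C/C=C/C=C(C)/C#C)C(C)(C)C[C@H](O)C1
F3 | step 12 | bromo ylidenebutenolide: (5Z)-3-bromo-5-[(2E,4E,6E,8E)-11-[(R)-4-hydroxy-2,6,6-trimethylcyclohex-1-en-1-yl]-2,9-dimethylundeca-2,4,6,8-tetraen-10-yn-1-ylidene]furan-2(5H)-one | CC1=C(C#C/C(C)=C/C=C/C=C/C=C(C)/C=C2C=C(Br)C(=O)O/2)C(C)(C)C[C@H](O)C1
F4 | step 12 | enyne: (R)-4-ethynyl-3,5,5-trimethylcyclohex-3-en-1-ol | CC1=C(C#C)C(C)(C)C[C@H](O)C1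
F5 | step 12 | epoxy alkyne: 1-ethynyl-4-hydroxy-2,2,6-trimethyl-7-oxabicyclo[4.1.0]heptane, oxirane cis to the hydroxyl, configuration as in 12 | C#C[C@@]1(O2)C(C)(C)C[C@H](O)C[C@@]12C
F6 | step 12 | ethynyl triol: 1-ethynyl-2,6,6-trimethylcyclohexane-1,2,4-triol, configuration as in 13 | C#C[C@@]1(O)C(C)(C)C[C@H](O)C[C@@]1(C)O
F7 | step 12 | vinylstannane: 2,6,6-trimethyl-1-[(E)-2-(tributylstannyl)ethenyl]cyclohexane-1,2,4-triol, configuration as in 13 | CCCC[Sn](CCCC)(CCCC)/C=C/[C@@]1(O)C(C)(C)C[C@H](O)C[C@@]1(C)O
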